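## Retrosynthetic overview

1. Ferulate ester: the C=C is made by Knoevenagel–Doebner condensation with vanillin and the ester C–O by malonylation of the (R)-chromenyl-methanol; the ferulate ring is bought.
2. The chromene comes from a bridged tricyclic ether by acid E1 opening of its benzylic C–O bond, which creates C3=C4 and frees the CH2OH.
3. The bridged ether comes from a 3-methoxy-5-acetyl-salicylaldehyde and methallyl alcohol by a one-pot oxa-[4+2]/ether-exchange; C2 is set here.
4. The salicylaldehyde comes from acetovanillone by ortho-formylation.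
5. Ring order: the arene is bought; the pyran ring and the oxolane bridge close in the same operation; the bridge is then opened; no ring is formed afterwards.

Assumption: the stereocentre (chromene C2) is R by CIP; which antipode of the chiral acid gives this sense cannot be predicted and must be fixed by one test run (both antipodes are available).

## Route

Step 1
Reactants: 1 1-(4-hydroxy-3-methoxyphenyl)ethan-1-one (acetovanillone)
Product: 2 5-acetyl-2-hydroxy-3-methoxybenzaldehyde
Conditions: hexamethylenetetramine (2 equiv), TFA, 90 °C; then 3 M aq. HCl, 60 °C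
Reagents that add atoms: hexamethylenetetramine, C1N2CN3CN1CN(C2)C3; water, O
Why: Duff ortho-formylation (iminium aminomethylation ortho to the phenol, internal redox to the benzyl iminium, hydrolysis); the only free position ortho to OH is C5, and the same reaction is known on vanillin.

Step 2
Reactants: 2 5-acetyl-2-hydroxy-3-methoxybenzaldehyde; 3 2-methylprop-2-en-1-ol (methallyl alcohol)
Product: 6 1-[(2R,5R)-9-methoxy-2-methyl-2,3-dihydro-5H-2,5-methano-1,4-benzodioxepin-7-yl]ethan-1-one, via O-methallyl o-quinone methide 4 (not isolated), via 4-methallyloxychroman 5 (not isolated)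
Conditions: 3 (2.2 equiv), confined chiral imidodiphosphorimidate (IDPi) Brønsted acid (3 mol%), 5 Å MS, CHCl3, −20 °C; evaporate excess 3, CHCl3 (0.02 M), 0 °C; Et3N
Reagents that add atoms: none
Why: Proposed new method: the acid condenses 2 with 3 to the O-methallyl oxocarbenium ion (protonated o-quinone methide 4) held as a chiral contact ion pair; a second molecule of 3 adds in an asynchronous inverse-demand oxa-[4+2] (CH2 terminus to the benzylic carbon, phenol oxygen to the tertiary carbon, Markovnikov), with its OH hydrogen-bonded to the anion so that CH3 and CH2OH are differentiated and C2 is set as R; benzylic ether exchange then replaces the 4-methallyloxy group of 5 by the tethered CH2OH, which can only close cis and so fixes C5 as R, giving pyran ring and oxolane bridge in one operation; closest known reactions are the confined-acid asymmetric Prins cyclisation of salicylaldehydes with 3-methylbut-3-en-1-ol, the Lewis-acid three-component o-quinone methide [4+2] of salicylaldehydes with 1,1-disubstituted alkenes to 4-alkoxychromans, and Prins bicyclisations in which a phenol traps the tertiary cation.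

Step 3
Reactants: 6 1-[(2R,5R)-9-methoxy-2-methyl-2,3-dihydro-5H-2,5-methano-1,4-benzodioxepin-7-yl]ethan-1-one
Product: 7 1-[(2R)-2-(hydroxymethyl)-8-methoxy-2-methyl-2H-chromen-6-yl]ethan-1-one
Conditions: CSA (10 mol%), PhMe, 60 °C; Et3N
Reagents that add atoms: none
Why: Acid-catalysed E1 elimination through the same benzylic cation as in the standard TsOH dehydration of chroman-4-ols to 2H-chromenes: the benzylic C5–O4 bond ionises (cation stabilised by the ortho ring oxygen), the bridge CH2 carries the only β-hydrogens, and loss of one gives the conjugated chromene and frees CH2OH, driven by strain release and conjugation; C2 is not touched and stays R.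

Step 4
Reactants: 7 1-[(2R)-2-(hydroxymethyl)-8-methoxy-2-methyl-2H-chromen-6-yl]ethan-1-one; 8 2,2-dimethyl-1,3-dioxane-4,6-dione (Meldrum's acid); 9 4-hydroxy-3-methoxybenzaldehyde (vanillin)
Product: 11 [(2R)-6-acetyl-8-methoxy-2-methyl-2H-chromen-2-yl]methyl (2E)-3-(4-hydroxy-3-methoxyphenyl)prop-2-enoate, via malonic half-ester 10 (not isolated)
Conditions: 8 (1.1 equiv), PhMe, 85 °C; then 9 (1.2 equiv), pyridine, piperidine (10 mol%), 80 °C
Reagents that add atoms: none
Why: Alcoholysis of Meldrum's acid (acetone lost) gives the malonic half-ester, and Knoevenagel–Doebner condensation with vanillin followed by decarboxylation gives the E-cinnamate; the free phenol needs no protection, the aryl methyl ketone is far less electrophilic than the aldehyde, and 80–85 °C is kept low to avoid racemisation of the 2H-chromene by electrocyclic ring opening.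

## Compound list

1 | 1-(4-hydroxy-3-methoxyphenyl)ethan-1-one (acetovanillone) | CC(=O)c1ccc(O)c(OC)c1 | starting material
2 | 5-acetyl-2-hydroxy-3-methoxybenzaldehyde | CC(=O)c1cc(C=O)c(O)c(OC)c1 | intermediate
3 | 2-methylprop-2-en-1-ol (methallyl alcohol) | C=C(C)CO | starting material
4 | 4-acetyl-2-methoxy-6-{[(2-methylprop-2-en-1-yl)oxy]methylidene}cyclohexa-2,4-dien-1-one (neutral o-quinone methide form of the O-methallyl oxocarbenium ion) | O=C1C(=COCC(C)=C)C=C(C(C)=O)C=C1OC | intermediate
5 | 1-{(2R,4RS)-2-(hydroxymethyl)-8-methoxy-2-methyl-4-[(2-methylprop-2-en-1-yl)oxy]-3,4-dihydro-2H-chromen-6-yl}ethan-1-one (C4 epimers) | OC[C@@]1(C)CC(OCC(C)=C)c2cc(C(C)=O)cc(OC)c2O1 | intermediate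
6 | 1-[(2R,5R)-9-methoxy-2-methyl-2,3-dihydro-5H-2,5-methano-1,4-benzodioxepin-7-yl]ethan-1-one (aryl O1–C2 quaternary with CH3; C3H2–O4–C5H benzylic; CH2 bridge C2–C5) | C[C@]12CO[C@H](C1)c1cc(C(C)=O)cc(OC)c1O2 | intermediate
7 | 1-[(2R)-2-(hydroxymethyl)-8-methoxy-2-methyl-2H-chromen-6-yl]ethan-1-one | OC[C@@]1(C)C=Cc2cc(C(C)=O)cc(OC)c2O1 | intermediate
8 | 2,2-dimethyl-1,3-dioxane-4,6-dione (Meldrum's acid) | CC1(C)OC(=O)CC(=O)O1 | starting material
9 | 4-hydroxy-3-methoxybenzaldehyde (vanillin) | COc1cc(C=O)ccc1O | starting material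
10 | 3-{[(2R)-6-acetyl-8-methoxy-2-methyl-2H-chromen-2-yl]methoxy}-3-oxopropanoic acid | OC(=O)CC(=O)OC[C@@]1(C)C=Cc2cc(C(C)=O)cc(OC)c2O1 | intermediate
11 | [(2R)-6-acetyl-8-methoxy-2-methyl-2H-chromen-2-yl]methyl (2E)-3-(4-hydroxy-3-methoxyphenyl)prop-2-enoate | COc1cc(/C=C/C(=O)OC[C@@]2(C)C=Cc3cc(C(C)=O)cc(OC)c3O2)ccc1O | target

## Step count and risks

Total steps: 4. Longest linear sequence: 4 (1 → 2 → 6 → 7 → 11).

The three steps most likely to fail are steps 2, 3 and 4.

Step 2 is the largest risk. The asymmetric cycloaddition of an unactivated 1,1-disubstituted allylic alcohol is unprecedented, so the enantiomeric excess and the sense of induction are unknown. The strained bridged ether competes with its open 4-alkoxy form and with direct elimination to 7; any 7 formed is simply carried into step 4. Crystallisation of 6 is the planned ee upgrade. The fallback abandons the bicyclisation and sets the quaternary ether with palladium, setting out from 1 and coming back at 7. Iodination of 1 (NIS, cat. TsOH, MeCN) gives 1-(4-hydroxy-3-iodo-5-methoxyphenyl)ethan-1-one F1. Suzuki–Miyaura vinylation (potassium vinyltrifluoroborate, PdCl2(dppf), Cs2CO3, THF/H2O) gives 1-(3-ethenyl-4-hydroxy-5-methoxyphenyl)ethan-1-one F2. Pd-catalysed dynamic kinetic asymmetric etherification with racemic 2-methyl-2-vinyloxirane (Pd2(dba)3, Trost DACH-phenyl ligand, CH2Cl2) gives the branched tertiary ether 1-(3-ethenyl-4-{[(2R)-1-hydroxy-2-methylbut-3-en-2-yl]oxy}-5-methoxyphenyl)ethan-1-one F3. Ring-closing metathesis (Grubbs II, CH2Cl2, 40 °C) then closes the pyran ring to 7.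

Step 3 may stall in a protic equilibrium with re-closure. The acid may also ionise the tertiary allylic aryl ether of the product (loss of ee) or oligomerise the chromene. The fallback replaces reversible protonation by irreversible acylative cleavage, setting out from 6 and coming back at 7. Ac2O with catalytic Sc(OTf)3 (MeCN, 0 °C) acylates the bridging oxygen; the benzylic C–O bond breaks and elimination gives [(2R)-6-acetyl-8-methoxy-2-methyl-2H-chromen-2-yl]methyl acetate F4. Methanolysis (K2CO3, MeOH, 0 °C) returns 7.

Step 4 may suffer from slow acylation of the neopentyl-type alcohol, a sluggish Knoevenagel step with the phenolic aldehyde, or partial racemisation on long heating. The fallback is a room-temperature acylation with a protected cinnamic acid, setting out from 7 and coming back at 11. Coupling with commercial (E)-4-acetoxy-3-methoxycinnamic acid (EDC·HCl, DMAP, CH2Cl2, 20 °C) gives [(2R)-6-acetyl-8-methoxy-2-methyl-2H-chromen-2-yl]methyl (2E)-3-(4-acetoxy-3-methoxyphenyl)prop-2-enoate F5. Selective aminolysis of the aryl acetate (pyrrolidine, CH2Cl2, 0 °C) gives 11.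

## Further compounds

F1 | step 2 | 1-(4-hydroxy-3-iodo-5-methoxyphenyl)ethan-1-one | CC(=O)c1cc(I)c(O)c(OC)c1
F2 | step 2 | 1-(3-ethenyl-4-hydroxy-5-methoxyphenyl)ethan-1-one | CC(=O)c1cc(C=C)c(O)c(OC)c1
F3 | step 2 | 1-(3-ethenyl-4-{[(2R)-1-hydroxy-2-methylbut-3-en-2-yl]oxy}-5-methoxyphenyl)ethan-1-one | OC[C@@](C)(C=C)Oc1c(C=C)cc(C(C)=O)cc1OC
F4 | step 3 | [(2R)-6-acetyl-8-methoxy-2-methyl-2H-chromen-2-yl]methyl acetate | CC(=O)OC[C@@]1(C)C=Cc2cc(C(C)=O)cc(OC)c2O1
F5 | step 4 | [(2R)-6-acetyl-8-methoxy-2-methyl-2H-chromen-2-yl]methyl (2E)-3-(4-acetoxy-3-methoxyphenyl)prop-2-enoate | COc1cc(/C=C/C(=O)OC[C@@]2(C)C=Cc3cc(C(C)=O)cc(OC)c3O2)ccc1OC(C)=O
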